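The vessel was closed and stirred. I followed one molecule of starting material in it and asked for its chance of being product late in the run, which is the fraction of the charge turned.

| flask | starting material | time |
|---|---|---|
| Thursday's | 200 mM |  |
| Tuesday's | 400 mM |  |
| Wednesday's | 700 mM | 15 min |

- Thursday's run (time / min: [product] / mM): 0.67: 10.0; 2.0: 25.1; 3.9: 52.3; 6.1: 80.9; 8.8: 115.7; 12: 146.0; 15: 163.9
- Tuesday's run (time / min: [product] / mM): 0.67: 13.5; 2.0: 44.9; 3.9: 87.6; 6.1: 138.0; 8.8: 200.6; 12: 266.9; 15: 322.2

(readings scatter by 2 mM)

- order of the initial rate in [starting material], near the charge of the Thursday's run, the rate being that where two percent of its starting material are product (one fixed amount of product, the same in the runs compared)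
- product in the Wednesday's run at 15 min, as a share of the starting material charged
- which of these the readings show (the product decays / nothing beyond the main steps / the substrate is lost by itself / the substrate pairs with itself)

- Overall: starting material -> product.
- Constant volume, constant temperature.
- Bound and free are read together.
- An order is taken over about fifteen percent of the charge, up and down.

At 15 min that chance was 82.0% in Thursday's run and 80.5% in Tuesday's. I called the fall in that fraction for each doubling of the charge the slip, and these runs put it at 1.4 percentage points. That reading carries a scatter of 1.1 points, so it is rough. Going from Tuesday's charge to Wednesday's is 0.807 of such steps, so I reckoned 79.4% for Wednesday's run at 15 min.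

One number was not enough: at 6.1 min the fractions were 40.5% in Thursday's run and 34.5% in Tuesday's, a slip larger than the one at 15 min, at 5.9 points. At that time Tuesday's run had made 1.71 times Thursday's product, less than the ratio of the charges, and I read that as an order of 0.770 across the two charges. I chose pairing of the starting material.

The forecast gave order 0.8, 69% and the substrate pairs with itself, its share coming from “a saturating extrapolation”. That share is lower than mine.

Wednesday's run gave 78.7% of its charge as product at 15 min; the order near Thursday's charge came to 0.62, and the readings show that the substrate pairs with itself.

    starting material → product (0.1926 /min)
    starting material + product → 2 product (0.6060 /M/min)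
    2 starting material ⇌ idle substrate dimer, settled at all times (12.40 /M)

The pairing constant in these steps is 12.4 /M. Wednesday's fraction stood 0.70 points under my reckoning. From Tuesday's run to Wednesday's the slip came to 2.3 points, and from Thursday's run to Wednesday's it came to 1.8 points.

The data are calculated for substances that don't exist.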